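Labdane numbering is used (ring A: C1–C5 and C10; ring B: C5–C10). Everything rests on the C4–C5 bond. C4 carries the gem-dimethyl group and supports a tertiary cation, while C5 is the α-carbon of the C6 oxygen function. Ring A is therefore closed last, by TiCl4-induced intramolecular α-tert-alkylation of a ring B 2-silyloxydiene. One operation forges this hindered bond beside quaternary C10 and unveils the 6-oxo-7-ene that later delivers both oxygens. The precursor is a monocyclic cyclohexadiene bearing C9, C10 (from an asymmetric conjugate addition–alkylation) and a 4-chloro-4-methylpentyl arm. C5 remains enolisable and is set afterwards.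

Key step: step 7

Assumption: α and β mean the lower and upper face of the decalin in the usual labdane drawing, and the ligand enantiomer used in step 1 is the one that leads to the (R)-configured enolate 5.

Step 1
Reactants: 1 5-bromo-2-methylpent-2-ene; 2 3-methylcyclohex-2-en-1-one; 3 1-bromobut-2-yne
Product: 6 (2R,3R)-2-(but-2-yn-1-yl)-3-methyl-3-(4-methylpent-3-en-1-yl)cyclohexan-1-one, via Grignard reagent 4 (not isolated), via magnesium enolate 5 (not isolated)
Conditions: 1, Mg, Et2O, reflux; then 2, Cu(OTf)2 (3 mol %), chiral hydroxyalkyl N-mesitylimidazolinium PF6 salt (4 mol %), Et2O, −30 °C; then 3, DMPU, THF, −30 °C to rt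
Reagents that add atoms: none
Why: A copper–NHC-catalysed asymmetric conjugate addition of the Grignard reagent sets quaternary C10 under catalyst control, and the regiodefined enolate is alkylated at C9 anti to the chain just delivered (tandem vicinal difunctionalisation), which places the butynyl group cis to the C10 methyl group.

Step 2
Reactants: 6 (2R,3R)-2-(but-2-yn-1-yl)-3-methyl-3-(4-methylpent-3-en-1-yl)cyclohexan-1-one
Product: 9 (5S,6R)-6-(but-2-yn-1-yl)-5-methyl-5-(4-methylpent-3-en-1-yl)cyclohex-2-en-1-one, via lithium enolate 7 (not isolated), via sulfilimine adduct 8 (not isolated)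
Conditions: LiN(i-Pr)2, THF, −78 °C; then PhS(Cl)=N-t-Bu, −78 °C
Reagents that add atoms: none
Why: Kinetic deprotonation at the unhindered C7 methylene, trapping with the sulfinimidoyl chloride and syn elimination (Mukaiyama dehydrogenation) give the C6=C7 enone without touching C9 or C10.

Step 3
Reactants: 9 (5S,6R)-6-(but-2-yn-1-yl)-5-methyl-5-(4-methylpent-3-en-1-yl)cyclohex-2-en-1-one
Product: 10 (5S,6R)-6-(but-2-yn-1-yl)-1,5-dimethyl-5-(4-methylpent-3-en-1-yl)cyclohex-2-en-1-ol (both C1 epimers)
Conditions: MeLi, Et2O, −78 °C; then H2O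
Reagents that add atoms: methyllithium, [Li]C
Why: Hard methyllithium adds 1,2 to the enone carbonyl C8 and brings in C17, and the configuration of the new carbinol centre does not matter because step 4 erases it.

Step 4
Reactants: 10 (5S,6R)-6-(but-2-yn-1-yl)-1,5-dimethyl-5-(4-methylpent-3-en-1-yl)cyclohex-2-en-1-ol
Product: 11 (4R,5S)-4-(but-2-yn-1-yl)-3,5-dimethyl-5-(4-methylpent-3-en-1-yl)cyclohex-2-en-1-one
Conditions: pyridinium chlorochromate C5H5NH[CrO3Cl], NaOAc, 4 Å molecular sieves, CH2Cl2, rt
Reagents that add atoms: pyridinium chlorochromate, [O-][Cr](=O)(=O)Cl.c1cc[nH+]cc1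
Why: In the Babler–Dauben oxidative transposition the tertiary allylic chromate ester undergoes a [3,3] shift to C6 and is oxidised there, which moves the oxygen function from C8 to C6 and leaves the C7=C8 double bond with its methyl group.

Step 5
Reactants: 11 (4R,5S)-4-(but-2-yn-1-yl)-3,5-dimethyl-5-(4-methylpent-3-en-1-yl)cyclohex-2-en-1-one
Product: 12 (4R,5S)-4-(but-2-yn-1-yl)-5-(4-chloro-4-methylpentyl)-3,5-dimethylcyclohex-2-en-1-one
Conditions: dry HCl (4 M in dioxane), CH2Cl2, −20 °C
Reagents that add atoms: hydrogen chloride, Cl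
Why: Markovnikov hydrochlorination occurs only at the electron-rich trisubstituted alkene, because the enone double bond and the internal alkyne are far less basic, and it puts the SN1-active leaving group on C4.

Step 6
Reactants: 12 (4R,5S)-4-(but-2-yn-1-yl)-5-(4-chloro-4-methylpentyl)-3,5-dimethylcyclohex-2-en-1-one
Product: 14 trimethylsilyl dienol ether of 12 (C5=C6(OSiMe3)–C7=C8; C9 and C10 as in 12), via lithium dienolate 13 (not isolated)
Conditions: LiN(i-Pr)2, THF, −78 °C; then Me3SiCl; pentane, filtration
Reagents that add atoms: chlorotrimethylsilane, C[Si](C)(C)Cl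
Why: Kinetic deprotonation of a 3-methylcyclohexenone removes the α′ proton at C5, and O-silylation fixes the cross-conjugated 2-silyloxydiene whose nucleophilic terminus is C5.

Step 7
Reactants: 14 trimethylsilyl dienol ether of 12
Product: 15 cis-fused (5β-H) 14,15-dinorlabd-7-en-12-yn-6-one
Conditions: TiCl4 (1.1 equiv), 2,6-di-tert-butylpyridine (0.3 equiv), CH2Cl2, −78 to −40 °C; then aq NaHCO3
Reagents that add atoms: none
Why: TiCl4 ionises the tertiary C4–Cl bond, C5 (the terminal carbon of the 2-silyloxydiene) captures the C4 cation, and chloride removes the silyl group from the resulting oxocarbenium ion to release the 6-oxo-7-ene. The closest known reaction is the Lewis-acid-induced α-tert-alkylation of silyl enol ethers with SN1-active halides (Reetz alkylation, the SN1 counterpart of the Mukaiyama reactions), used here intramolecularly. Ring A closes in a 6-(enolendo)-exo mode through a chair-like six-membered transition state. C5 is the only new stereocentre: the three-carbon tether hangs from the α face of C10 and can reach only the α lobe of C5, so the substrate enforces the cis fusion (5β-H), which is accepted because C5 stays enolisable and is inverted in step 8, whereas C4 is not stereogenic. The step needs C-alkylation at C5 rather than at oxygen, C7 or the alkyne, and ring size secures this, since every alternative would need an eight-membered or bridged ring. Loss of a proton from the cation is the main competitor and is held back by the low temperature and by the hindered pyridine, which scavenges the acid that would otherwise cleave the silyl enol ether.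

Step 8
Reactants: 15 cis-fused (5β-H) 14,15-dinorlabd-7-en-12-yn-6-one
Product: 17 trans-fused (5α-H,9α-H,10β-methyl) 14,15-dinorlabd-7-en-12-yn-6-one, via lithium dienolate 16 (not isolated)
Conditions: LiN(i-Pr)2, THF, −78 to −20 °C; then AcOH, THF, −78 °C
Reagents that add atoms: none
Why: Deprotonation at C5, the only α′ position, gives the planar cross-conjugated dienolate, and kinetic protonation comes from the α face because the β face is screened by the axial methyl groups on C4 and C10, so the trans fusion results while the γ centre C9 is not touched.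

Step 9
Reactants: 17 trans-fused 14,15-dinorlabd-7-en-12-yn-6-one
Product: 18 7α,8α-epoxy-14,15-dinorlabd-12-yn-6-one
Conditions: 30% H2O2, NaOH (cat.), MeOH, 0 °C
Reagents that add atoms: hydrogen peroxide, OO
Why: Weitz–Scheffer nucleophilic epoxidation affects only the electron-poor C7=C8 bond, and hydroperoxide attacks C8 from the α face, anti to the axial C10 methyl group, which fixes the C8–O bond as 8α.

Step 10
Reactants: 18 7α,8α-epoxy-14,15-dinorlabd-12-yn-6-one
Product: 20 14,15-dinorlabd-12-yne-6α,8α-diol, via hydroxy ketone 19 (not isolated)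
Conditions: SmI2 (5 equiv), Et3N, H2O, THF, 0 °C to rt
Reagents that add atoms: none
Why: Single-electron reduction first cleaves the C7–O bond of the epoxy ketone with retention of the 8α C–O bond, and then takes the C6 ketone through its ketyl to the more stable equatorial 6α-alcohol, as in dissolving-metal ketone reductions, while the isolated alkyne is inert.

Step 11
Reactants: 20 14,15-dinorlabd-12-yne-6α,8α-diol
Product: 22 (12E)-labda-12,14-diene-6α,8α-diol, via alkenylzirconocene 21 (not isolated)
Conditions: Cp2Zr(H)Cl (3.3 equiv), THF, rt to 40 °C; then vinyl bromide, Pd(PPh3)4 (5 mol %), ZnCl2 (20 mol %), THF, rt; then H2O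
Reagents that add atoms: vinyl bromide, C=CBr
Why: Syn hydrozirconation places zirconium on C13, the less hindered alkyne carbon next to the methyl group, and the Negishi coupling with vinyl bromide proceeds with retention, which gives the (12E)-diene.

Step 12
Reactants: 22 (12E)-labda-12,14-diene-6α,8α-diol; 23 angelic acid
Product: 25 (5S,6S,8R,9R,10S,12E)-8-hydroxylabda-12,14-dien-6-yl (Z)-2-methylbut-2-enoate, via mixed anhydride 24 (not isolated)
Conditions: 23, 2,4,6-trichlorobenzoyl chloride, Et3N, toluene, rt; then 22, toluene, 75 °C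
Reagents that add atoms: none
Why: Yamaguchi-type mixed-anhydride acylation without a nucleophilic catalyst transfers the angeloyl group without Z-to-E isomerisation, and only the secondary 6α-hydroxyl reacts because the 8α-hydroxyl is tertiary.

Compound list
1 | 5-bromo-2-methylpent-2-ene | CC(C)=CCCBr | starting material
2 | 3-methylcyclohex-2-en-1-one | CC1=CC(=O)CCC1 | starting material
3 | 1-bromobut-2-yne | CC#CCBr | starting material
4 | (4-methylpent-3-en-1-yl)magnesium bromide | CC(C)=CCC[Mg]Br | intermediate
5 | bromomagnesium enolate of (R)-3-methyl-3-(4-methylpent-3-en-1-yl)cyclohexanone | C[C@]1(CCC=C(C)C)CCCC(O[Mg]Br)=C1 | intermediate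
6 | (2R,3R)-2-(but-2-yn-1-yl)-3-methyl-3-(4-methylpent-3-en-1-yl)cyclohexan-1-one | CC#CC[C@@H]1[C@@](C)(CCC=C(C)C)CCCC1=O | intermediate
7 | kinetic lithium enolate of 6 (C7=C8–OLi) | CC#CC[C@@H]1[C@@](C)(CCC=C(C)C)CCC=C1O[Li] | intermediate
8 | C7 S-phenyl-N-tert-butylsulfilimine adduct of 6 | CC#CC[C@@H]1[C@@](C)(CCC=C(C)C)CCC(C1=O)S(=NC(C)(C)C)c1ccccc1 | intermediate
9 | (5S,6R)-6-(but-2-yn-1-yl)-5-methyl-5-(4-methylpent-3-en-1-yl)cyclohex-2-en-1-one | CC#CC[C@@H]1[C@@](C)(CCC=C(C)C)CC=CC1=O | intermediate
10 | (5S,6R)-6-(but-2-yn-1-yl)-1,5-dimethyl-5-(4-methylpent-3-en-1-yl)cyclohex-2-en-1-ol, both C1 epimers | CC#CC[C@@H]1[C@@](C)(CCC=C(C)C)CC=CC1(C)O | intermediate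
11 | (4R,5S)-4-(but-2-yn-1-yl)-3,5-dimethyl-5-(4-methylpent-3-en-1-yl)cyclohex-2-en-1-one | CC#CC[C@@H]1[C@@](C)(CCC=C(C)C)CC(=O)C=C1C | intermediate
12 | (4R,5S)-4-(but-2-yn-1-yl)-5-(4-chloro-4-methylpentyl)-3,5-dimethylcyclohex-2-en-1-one | CC#CC[C@@H]1[C@@](C)(CCCC(C)(C)Cl)CC(=O)C=C1C | intermediate
13 | cross-conjugated lithium dienolate of 12 (C5=C6–OLi) | CC#CC[C@@H]1[C@@](C)(CCCC(C)(C)Cl)C=C(O[Li])C=C1C | intermediate
14 | trimethylsilyl dienol ether of 12 (2-silyloxy-1,3-diene, C9 and C10 as in 12) | CC#CC[C@@H]1[C@@](C)(CCCC(C)(C)Cl)C=C(O[Si](C)(C)C)C=C1C | intermediate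
15 | cis-fused (5β-H) 14,15-dinorlabd-7-en-12-yn-6-one, (4S,4aR,8aR)-4-(but-2-yn-1-yl)-3,4a,8,8-tetramethyl-4a,5,6,7,8,8a-hexahydronaphthalen-1(4H)-one | CC#CC[C@@H]1[C@@]2(C)CCCC(C)(C)[C@H]2C(=O)C=C1C | intermediate
16 | lithium dienolate of 15 (C5=C6–OLi) | CC#CC[C@@H]1[C@@]2(C)CCCC(C)(C)C2=C(O[Li])C=C1C | intermediate
17 | trans-fused (5α-H) 14,15-dinorlabd-7-en-12-yn-6-one, (4S,4aR,8aS)-4-(but-2-yn-1-yl)-3,4a,8,8-tetramethyl-4a,5,6,7,8,8a-hexahydronaphthalen-1(4H)-one | CC#CC[C@@H]1[C@@]2(C)CCCC(C)(C)[C@@H]2C(=O)C=C1C | intermediate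
18 | 7α,8α-epoxy-14,15-dinorlabd-12-yn-6-one | CC#CC[C@@H]1[C@@]2(C)CCCC(C)(C)[C@@H]2C(=O)[C@H]3O[C@@]13C | intermediate
19 | 8α-hydroxy-14,15-dinorlabd-12-yn-6-one | CC#CC[C@@H]1[C@@]2(C)CCCC(C)(C)[C@@H]2C(=O)C[C@@]1(C)O | intermediate
20 | 14,15-dinorlabd-12-yne-6α,8α-diol | CC#CC[C@@H]1[C@@]2(C)CCCC(C)(C)[C@@H]2[C@@H](O)C[C@@]1(C)O | intermediate
21 | C13 alkenylzirconocene chloride of 20, both hydroxyls bound as zirconocene alkoxides | C/C(=C\C[C@@H]1[C@@]2(C)CCCC(C)(C)[C@@H]2[C@@H](O[Zr](Cl)(C3C=CC=C3)C3C=CC=C3)C[C@@]1(C)O[Zr](Cl)(C3C=CC=C3)C3C=CC=C3)[Zr](Cl)(C3C=CC=C3)C3C=CC=C3 | intermediate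
22 | (12E)-labda-12,14-diene-6α,8α-diol | C=C/C(C)=C/C[C@@H]1[C@@]2(C)CCCC(C)(C)[C@@H]2[C@@H](O)C[C@@]1(C)O | intermediate
23 | angelic acid, (Z)-2-methylbut-2-enoic acid | C/C=C(/C)C(=O)O | starting material
24 | angelic 2,4,6-trichlorobenzoic anhydride | C/C=C(/C)C(=O)OC(=O)c1c(Cl)cc(Cl)cc1Cl | intermediate
25 | 6α-angeloyloxy-8α-hydroxylabda-12E,14-diene (CNP0582767.1) | C=C/C(C)=C/C[C@@H]1[C@@]2(C)CCCC(C)(C)[C@@H]2[C@@H](OC(=O)/C(C)=C\C)C[C@@]1(C)O | target

Total step count: 12. Longest linear sequence: 12 steps (from 1 or 2 to 25).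

Steps most likely to fail

**Step 7.** The ionised side arm may lose a proton faster than C5 captures it, and the acid set free would then strip the silyl group from the diene. The fallback goes from 11 back to 15. The side-chain alkene of 11 is epoxidised chemoselectively with mCPBA to the epoxy enone F1. Kinetic silylation as in step 6 gives the epoxy silyl dienol ether F2. MeAlCl2 in CH2Cl2 at −78 °C then starts an epoxide-initiated cation–olefin cyclisation that the silyl enol ether terminates, leading to the cis-fused 3-hydroxy enone F3. Acylation with 1,1′-thiocarbonyldiimidazole gives the imidazolylthiocarbonate F4, and Barton–McCombie deoxygenation (Bu3SnH, AIBN, toluene, 80 °C) returns 15.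

**Step 1.** Proton exchange between the hindered magnesium enolate and the product may move the site of alkylation to C7. The electrophile may also discriminate poorly between the two faces of C9. The fallback goes from 2 and 4 back to 6. The conjugate addition is quenched with Me3SiCl and the silyl enol ether F5 is isolated. MeLi in THF then releases the regiodefined, amine-free lithium enolate F6, which is alkylated with 3 at −78 °C in THF–DMPU, where alkylation should outrun proton transfer. The C9 epimers are separated at this stage.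

**Step 8.** The C5–H bond lies between two quaternary carbons, so deprotonation may be slow. The amide base may instead remove a γ proton, which would erode C9. The fallback goes from 15 back to 17. Soft enolisation with Me3SiOTf and Et3N in CH2Cl2 gives the fully substituted silyl dienol ether F7. Its protodesilylation with Bu4NF–AcOH in THF at −78 °C delivers the proton to the open α face of C5.

Further compounds
F1 | step 7 | (4R,5S)-4-(but-2-yn-1-yl)-5-[2-(3,3-dimethyloxiran-2-yl)ethyl]-3,5-dimethylcyclohex-2-en-1-one (epoxide epimers) | CC#CC[C@@H]1[C@@](C)(CCC2OC2(C)C)CC(=O)C=C1C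
F2 | step 7 | trimethylsilyl dienol ether of F1 | CC#CC[C@@H]1[C@@](C)(CCC2OC2(C)C)C=C(O[Si](C)(C)C)C=C1C
F3 | step 7 | cis-fused (5β-H) 3-hydroxy-14,15-dinorlabd-7-en-12-yn-6-one (C3 epimers) | CC#CC[C@@H]1[C@@]2(C)CCC(O)C(C)(C)[C@H]2C(=O)C=C1C
F4 | step 7 | O-(imidazol-1-ylthiocarbonyl) derivative of F3 | CC#CC[C@@H]1[C@@]2(C)CCC(OC(=S)n3ccnc3)C(C)(C)[C@H]2C(=O)C=C1C
F5 | step 1 | trimethylsilyl enol ether of (R)-3-methyl-3-(4-methylpent-3-en-1-yl)cyclohexanone (C8=C9) | C[C@]1(CCC=C(C)C)CCCC(O[Si](C)(C)C)=C1
F6 | step 1 | lithium enolate of (R)-3-methyl-3-(4-methylpent-3-en-1-yl)cyclohexanone (C8=C9) | C[C@]1(CCC=C(C)C)CCCC(O[Li])=C1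
F7 | step 8 | trimethylsilyl dienol ether of 15 (C5=C6(OSiMe3)–C7=C8) | CC#CC[C@@H]1[C@@]2(C)CCCC(C)(C)C2=C(O[Si](C)(C)C)C=C1C
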